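## Retrosynthetic overview

1. Target 6 ⇒ 5: the saturated C18 linker comes from hydrogenating a mid-chain alkene in the last step.
2. 5 ⇒ 3 + 4: cross-metathesis joins a dec-9-enyl arm on the pyrrole to undec-10-enenitrile (8 + 2 + 8 carbons = the C18 linker, with the nitrile already in place).
3. 3 ⇒ 1 + 2: the pyrrole C5–C(sp3) bond is made by a new photochemical radical anti-Markovnikov hydroheteroarylation of deca-1,9-diene with 5-bromo-1H-pyrrole-2-carbaldehyde.
4. Rings: the only ring, the 2-formylpyrrole, is bought intact as 1; no ring is formed in the route.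

Assumption: the target has no stereocentre and no stereogenic double bond, so it is one achiral compound and needs no stereocontrol; 1, 2 and 4 are taken as catalogue chemicals.

## Route

Step 1
Reactants: 1 5-bromo-1H-pyrrole-2-carbaldehyde; 2 deca-1,9-diene
Product: 3 5-(dec-9-en-1-yl)-1H-pyrrole-2-carbaldehyde
Conditions: 2 (5 equiv), 2,4,5,6-tetrakis(diphenylamino)isophthalonitrile (4DPAIPN, 2 mol %), cyclohexanethiol (5 mol %), HCO2Na (3 equiv), DMSO/tBuOH 4:1 (0.2 M in 1), 450 nm LEDs, 25 °C, N2
Reagents that add atoms: none
Why: Proposed new method: a formate/thiol photoredox radical chain in which the thiyl radical abstracts hydrogen from formate to give the CO2 radical anion, this strong reductant cleaves the C–Br bond of 1 by dissociative electron transfer, the resulting 5-formylpyrrol-2-yl sigma radical adds very fast to the unsubstituted terminus of the excess diene (anti-Markovnikov, one of the two equivalent alkenes), and the secondary alkyl radical takes a hydrogen atom from the thiol in a polarity-matched transfer that returns the thiyl radical; the closest known reaction type is the photoredox radical hydroarylation of unactivated alkenes with pyridyl, azolyl and aryl halides, which to my knowledge has not been shown for an N-unprotected 2-bromopyrrole carrying a free formyl group.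

Step 2
Reactants: 3 5-(dec-9-en-1-yl)-1H-pyrrole-2-carbaldehyde; 4 undec-10-enenitrile
Product: 5 19-(5-formyl-1H-pyrrol-2-yl)nonadec-10-enenitrile (E/Z mixture)
Conditions: 4 (3 equiv), second-generation Hoveyda–Grubbs catalyst RuCl2(H2IMes)(=CH-C6H4-2-OiPr) (3 mol %), CH2Cl2 (0.1 M), 40 °C, slow Ar sweep
Reagents that add atoms: none
Why: Olefin cross-metathesis between two unhindered terminal alkenes of equal reactivity, where the excess of 4 pushes 3 statistically into the cross product, ethene leaves, and the E/Z ratio does not matter because the alkene is hydrogenated next.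

Step 3
Reactants: 5 19-(5-formyl-1H-pyrrol-2-yl)nonadec-10-enenitrile (E/Z mixture)
Product: 6 mycalenitrile 14 [19-(5-formyl-1H-pyrrol-2-yl)nonadecanenitrile]
Conditions: H2 (1 atm), 10% Pd/C, Ph2S (0.01 equiv), EtOAc, 25 °C
Reagents that add atoms: none
Why: Heterogeneous catalytic hydrogenation, in which sulfide-moderated Pd/C at 1 atm saturates the isolated 1,2-disubstituted alkene while the vinylogous-formamide aldehyde, the pyrrole ring and the nitrile stay untouched; no stereocentre is created.

## Compound list

1 | 5-bromo-1H-pyrrole-2-carbaldehyde | O=Cc1ccc(Br)[nH]1 | starting material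
2 | deca-1,9-diene | C=CCCCCCCC=C | starting material
3 | 5-(dec-9-en-1-yl)-1H-pyrrole-2-carbaldehyde | O=Cc1ccc(CCCCCCCCC=C)[nH]1 | intermediate
4 | undec-10-enenitrile | N#CCCCCCCCCC=C | starting material
5 | 19-(5-formyl-1H-pyrrol-2-yl)nonadec-10-enenitrile (E/Z mixture, alkene geometry not defined) | N#CCCCCCCCCC=CCCCCCCCCc1ccc(C=O)[nH]1 | intermediate
6 | mycalenitrile 14, 19-(5-formyl-1H-pyrrol-2-yl)nonadecanenitrile (achiral) | N#CCCCCCCCCCCCCCCCCCCc1ccc(C=O)[nH]1 | target

Total step count: 3
Longest linear sequence: 3 steps (1 → 3 → 5 → 6)

## Steps most likely to fail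

**Step 1 (the proposed new step).** The likely failures are plain hydrodebromination of 1 before the radical meets the alkene, single-electron reduction of the aldehyde, and loss of the thiol by thiol-ene addition to the diene. The fallback uses known chemistry, sets out from 1 and 2 and comes back at 3. Deca-1,9-diene 2 (4 equiv) is monohydroborated with 9-BBN-H in THF (0 to 25 °C) to give 9-(dec-9-en-1-yl)-9-borabicyclo[3.3.1]nonane F1. F1 is not isolated but coupled with 1 in a B-alkyl Suzuki–Miyaura reaction (PdCl2(dppf) 5 mol %, K3PO4 3 equiv, THF/DMF/H2O, 60 °C) to give 3. The excess diene ensures that no B–H remains to reduce the aldehyde.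

**Step 2.** The risk is a poor statistical cross-metathesis: homodimers that are hard to separate, or a catalyst slowed by the nitrile and the pyrrole aldehyde. The fallback avoids metathesis and hydrogenation altogether, sets out from 1 and comes back at 6. Commercial 8-bromooct-1-ene is converted with Mg in THF into oct-7-en-1-ylmagnesium bromide F2. F2 is added slowly to commercial 11-bromoundecanenitrile in a copper-catalysed alkyl–alkyl coupling (Li2CuCl4 3 mol %, NMP 4 equiv, THF, 0 to 20 °C) to give nonadec-18-enenitrile F3. Hydroboration of F3 with 9-BBN-H (THF, 25 °C) gives 19-(9-borabicyclo[3.3.1]nonan-9-yl)nonadecanenitrile F4. B-alkyl Suzuki–Miyaura coupling of F4 with 1 (PdCl2(dppf), K3PO4, THF/DMF/H2O, 60 °C) gives 6 directly.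

**Step 3.** The risk is over-reduction (aldehyde to alcohol or methyl, nitrile to amine) or incomplete saturation on the poisoned catalyst. The fallback saturates the chain before any pyrrole aldehyde is present, sets out from 4 and comes back at 6. Compound 4 is cross-metathesised with commercial 10-bromodec-1-ene (3 equiv of 4, RuCl2(H2IMes)(=CH-C6H4-2-OiPr) 3 mol %, CH2Cl2, 40 °C) to give 19-bromononadec-10-enenitrile F5. F5 is hydrogenated (H2 1 atm, 10% Pd/C, EtOAc, 25 °C) to 19-bromononadecanenitrile F6. F6 then alkylates commercial 1H-pyrrole-2-carbaldehyde at C5 by the known norbornene-mediated, N–H-directed C–H alkylation of electron-poor pyrroles with primary alkyl bromides under divalent palladium catalysis (PdCl2(MeCN)2 10 mol %, norbornene 2 equiv, KHCO3 3 equiv, DMA containing 0.5 M H2O, 90 °C) to give 6.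

## Further compounds

F1 | step 1 | 9-(dec-9-en-1-yl)-9-borabicyclo[3.3.1]nonane | C=CCCCCCCCCB1C2CCCC1CCC2
F2 | step 2 | oct-7-en-1-ylmagnesium bromide | C=CCCCCCC[Mg]Br
F3 | step 2 | nonadec-18-enenitrile | N#CCCCCCCCCCCCCCCCCC=C
F4 | step 2 | 19-(9-borabicyclo[3.3.1]nonan-9-yl)nonadecanenitrile | N#CCCCCCCCCCCCCCCCCCCB1C2CCCC1CCC2
F5 | step 3 | 19-bromononadec-10-enenitrile (E/Z mixture) | N#CCCCCCCCCC=CCCCCCCCCBr
F6 | step 3 | 19-bromononadecanenitrile | N#CCCCCCCCCCCCCCCCCCCBr
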